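The runs were computed from invented constants, and the scatter is random.

You cannot make more left-handed product than the partner charged, and 12.0 mM of partner stands against 20 mM of left-handed substrate. Partner is the limiting reagent, and counting one partner per product, the ceiling for autumn and noon is an excess of 42.9%. How far below that ceiling do they end?

| flask | left-handed substrate | right-handed substrate | partner | free catalyst | added ligand | remark | time |
|---|---|---|---|---|---|---|---|
| east | 30 mM | 30 mM | 12 mM | 46 µM | 0.16 mM | run made earlier |  |
| north-east | 20 mM | 20 mM | 12 mM | 23 µM | 0.16 mM | run made earlier |  |
| autumn | 20 mM | 20 mM | 12.0 mM | 46 µM | 0.16 mM |  | 30 min |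
| noon | 20 mM | 20 mM | 12.0 mM | 46 µM | 0.080 mM |  | 30 min |

| run | time / min | right-handed substrate / % | left-handed substrate / % | left-handed product / % |
|---|---|---|---|---|
| east | 1.33 | 49.8 | 49.1 | 0.8 |
| east | 4.00 | 49.9 | 47.1 | 2.9 |
| east | 6.00 | 50.2 | 46.7 | 3.4 |
| east | 10.0 | 49.7 | 45.1 | 5.2 |
| east | 15.0 | 50.1 | 43.1 | 6.9 |
| east | 20.0 | 50.0 | 41.9 | 8.1 |
| north-east | 3.00 | 49.8 | 48.6 | 0.7 |
| north-east | 6.00 | 49.7 | 48.1 | 2.1 |
| north-east | 10.0 | 50.3 | 45.9 | 3.4 |
| north-east | 12.0 | 49.9 | 45.4 | 3.9 |
| north-east | 15.0 | 50.1 | 44.6 | 4.7 |
| north-east | 20.0 | 49.8 | 43.5 | 6.5 |

(each reading ± 0.3 percentage points)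

* the flask that ends with the higher excess of right-handed substrate over left-handed substrate among what is left of the two, or "neither" when 2 percentage points or less lies between them (autumn / noon / neither)
* excess of right-handed substrate over left-handed substrate among what is left of the two at the end, autumn
* excess of right-handed substrate over left-handed substrate among what is left of the two at the end, noon

- free catalyst is single-handed; left-handed substrate and right-handed substrate are mirror images of each other, charged as a racemate, each of them at the stated concentration
- an excess is the difference of the two amounts in percent of their sum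
- an excess is below zero if the other one leads
- no earlier run changes the charge of added ligand; that part of a forecast is a guess

1. The first instants. Right-handed substrate stays flat, at 50.0% in the last east reading. So if x is the product made, the excess is x divided by the two substrate charges together less x. At 20.0 min, east has made 4.86 mM and north-east 2.60 mM. That ratio of 1.87 lies near the catalyst ratio of 2.00, although the substrate charges differ. I therefore let the rate follow [free catalyst] and take nothing from [left-handed substrate].

2. The middle. East makes 3.12 mM in its first 10.0 min but 1.74 mM in the next. I put this slowing on [partner] and take both its loss and the product rate as first order in it. Divide one rate by the other: time and [partner] drop out, leaving a constant at fixed catalyst. The east readings give a decay factor of 0.558 per 10.0 min and, extrapolated, a final product of 7.05 mM. So the partner share is 58.8%, the product made per partner lost. It is a reading, with the scatter of two points.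

3. The end. Autumn has the catalyst, partner and ligand of east. Over 30 min the factor applies 3 times, giving 5.83 mM of product and, by my reckoning, an excess of 17.1%. No earlier run changes the ligand, so my noon is a guess: within 2 percentage points of autumn, hence neither.

The forecast differs, saying noon, with 15% for autumn and 23% for noon, on the guess that “halving the ligand should speed the reaction”.

The flasks give 16.0% for autumn and 17.0% for noon, so neither.

    free catalyst + added ligand ⇌ idle complex (K = 9300 L mol⁻¹, k = 7210 L mol⁻¹ min⁻¹)
    partner → decomposed reagent (k = 0.0119 min⁻¹)
    partner + catalyst intermediate B → free catalyst + right-handed product (k = 294 L mol⁻¹ min⁻¹)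
    free catalyst + left-handed substrate ⇌ catalyst intermediate A (K = 410 L mol⁻¹, k = 14000 L mol⁻¹ min⁻¹)
    free catalyst → spent catalyst (k = 0.0251 min⁻¹)
    partner + catalyst intermediate A → free catalyst + left-handed product (k = 890 L mol⁻¹ min⁻¹)
    free catalyst + right-handed substrate ⇌ catalyst intermediate B (K = 24.0 L mol⁻¹, k = 14500 L mol⁻¹ min⁻¹)

Autumn lost 8.26 mM of partner for 5.76 mM of product, a share of 69.7% against my 58.8%. The excess of autumn stands on the right-handed side because catalyst intermediate B runs back to free catalyst and right-handed substrate: with that back step taken away, autumn goes from 16.0% to −6.96%. A neighbour of noon charged with 20 mM of partner lost 13.8 mM. My share makes that 8.10 mM of product, an excess of 25.4%, and autumn's share gives 9.61 mM, an excess of 31.6%. The neighbour ends at 29.7%.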